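**Plan**
- Cuts, in order: the C4–O acyl bond and the two C–O bonds of the 8,9-epoxide; then C7–C8 and C9–C10 of the seven-membered ring by a rhodium (5+2) cycloaddition; then the cyclopropane bonds C1–C10/C5–C10 and the C6–C7 bond; last the C1=C5 bond of the cyclopentene, back to (S)-terpinen-4-ol.
- Enabling feature: C7–C6–C5–C1–C10 is a vinylcyclopropane (C6=C7 on the C1–C5–C10 ring, fused to the cyclopentane at C1–C5) with the C6 oxygen as a silyl enol ether; C8–C9 come from a methyl silyl alkyne, and quaternary C1 is made beforehand as a cyclopropane carbon.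
- Forward order: cyclopentene (ozonolysis, aldol reclosure) → cyclopropane → seven-membered ring → C6 alcohol and C4 ester → epoxide.
- Stereochemistry: C4 from the chiral pool; the C6 carbinol by reagent control, relayed to C1/C5 by hydroxyl-directed cyclopropanation; C5–H by enol ether protonation; C6–OH by hydride delivery from the C4 hydroxyl; C8/C9 by epoxidation directed by the C6 hydroxyl.

Key step: step 8

Numbering used throughout: C1 (ring-fusion CMe), C2, C3 (CH2), C4 (C–O, isopropyl), C5 (ring-fusion CH), C6 (CHOH), C7 (CH2), C8 (CMe), C9 (CH), C10 (CH2). β is the face of the C1 methyl group. All bicyclic intermediates carry 1β-methyl, 4α-isopropyl and a 4β-oxygen.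

Assumption: (S)-(+)-terpinen-4-ol is used in enantiomerically enriched form (natural lots are not enantiopure). Because C6 is set by reagent control in step 4, material from the minor enantiomer becomes a diastereomer there and should be removable by chromatography.

**Step 1**
Reactants: 1 (S)-(+)-terpinen-4-ol
Product: 2 (S)-triethyl{[4-methyl-1-(propan-2-yl)cyclohex-3-en-1-yl]oxy}silane
Conditions: Et3SiOTf, 2,6-lutidine, CH2Cl2, 0 °C
Reagents that add atoms: triethylsilyl triflate, CC[Si](CC)(CC)OS(=O)(=O)C(F)(F)F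
Why: Silylation of a tertiary alcohol with a silyl triflate and a hindered base is routine, and the ether keeps the carbinol from closing a hemiketal on the later ketone or undergoing retro-aldol cleavage next to the aldehyde.

**Step 2**
Reactants: 2
Product: 4 (3S)-6-oxo-3-(propan-2-yl)-3-(triethylsilyloxy)heptanal, via ozonide 3 (not isolated)
Conditions: O3, CH2Cl2, −78 °C; then PPh3, −78 °C → rt
Reagents that add atoms: ozone, [O-][O+]=O
Why: Ozonolysis with reductive work-up cleaves the only C=C bond to the methyl ketone and the aldehyde without touching the silyl ether or the stereocentre.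

**Step 3**
Reactants: 4
Product: 5 (5R)-2-methyl-5-(propan-2-yl)-5-(triethylsilyloxy)cyclopent-1-ene-1-carbaldehyde
Conditions: piperidine (0.2 equiv), AcOH (0.2 equiv), benzene, 60 °C
Reagents that add atoms: none
Why: Intramolecular aldol condensation through the aldehyde enamine (the established conversion of 6-oxoheptanals into 2-methylcyclopent-1-enecarbaldehydes) closes the five-membered ring by 5-exo-trig attack of the aldehyde α-carbon on the methyl ketone and dehydrates to the conjugated enal; the carbinol centre is not involved.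

**Step 4**
Reactants: 5
Product: 6 (1R)-1-[(5R)-2-methyl-5-(propan-2-yl)-5-(triethylsilyloxy)cyclopent-1-en-1-yl]ethan-1-ol
Conditions: ZnMe2, Ti(OiPr)4, (1S,2S)-1,2-bis(trifluoromethanesulfonamido)cyclohexane (8 mol %), toluene, −20 → 0 °C
Reagents that add atoms: dimethylzinc, C[Zn]C
Why: Titanium bis(sulfonamide)-catalysed dialkylzinc addition to aldehydes is reagent-controlled, and the (1S,2S) ligand should deliver methyl to the Re face and set the (R)-carbinol at C6.

**Step 5**
Reactants: 6
Product: 7 (1R)-1-[(1S,2R,5R)-5-methyl-2-(propan-2-yl)-2-(triethylsilyloxy)bicyclo[3.1.0]hexan-1-yl]ethan-1-ol (cyclopropane CH2 cis to isopropyl, trans to OSiEt3)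
Conditions: ZnEt2, CH2I2, CH2Cl2, 0 °C → rt
Reagents that add atoms: diiodomethane, ICI
Why: Hydroxyl-directed Simmons–Smith cyclopropanation (Furukawa variant): with C6–H eclipsing the olefin to avoid A(1,3) strain with the cis methyl group, the zinc alkoxide of the (R)-carbinol sits on the α-face and delivers CH2 there, so C10 ends up anti to the silyloxy group and C1 and C5 are set together.

**Step 6**
Reactants: 7
Product: 8 1-[(1R,2R,5R)-5-methyl-2-(propan-2-yl)-2-(triethylsilyloxy)bicyclo[3.1.0]hexan-1-yl]ethan-1-one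
Conditions: Dess–Martin periodinane, NaHCO3, CH2Cl2, rt
Reagents that add atoms: none
Why: Dess–Martin oxidation of the secondary cyclopropyl carbinol gives the methyl ketone under buffered conditions that should leave the cyclopropylcarbinyl silyl ether intact.

**Step 7**
Reactants: 8
Product: 10 tert-butyldimethyl({1-[(1S,2R,5R)-5-methyl-2-(propan-2-yl)-2-(triethylsilyloxy)bicyclo[3.1.0]hexan-1-yl]ethenyl}oxy)silane, via lithium enolate 9 (not isolated)
Conditions: LiN(iPr)2, THF, −78 °C; then tBuMe2SiCl, HMPA, −78 → 0 °C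
Reagents that add atoms: tert-butyldimethylsilyl chloride, CC(C)(C)[Si](C)(C)Cl
Why: Enolate O-silylation; the methyl group holds the only α-hydrogens (C5 is quaternary), so only the 1-siloxyvinyl group can form.

**Step 8 (key step)**
Reactants: 10; 11 1-(trimethylsilyl)propyne
Product: 12 6-(tert-butyldimethylsilyloxy)-4β-(triethylsilyloxy)-9-(trimethylsilyl)dauca-5,8-diene
Conditions: [Rh(CO)2Cl]2 (5 mol %), 11 (3 equiv), ClCH2CH2Cl, 80 °C
Reagents that add atoms: none
Why: Monovalent rhodium binds the siloxyvinyl group and inserts into the C5–C10 cyclopropane bond, giving a rhodacycle with C10 as a primary alkyl ligand (no β-hydrogen, since C1 is quaternary) and C5–C6–C7 as an allyl ligand; the alkyne then inserts at C7 and reductive elimination joins C9 to C10. The closest known reaction is the [Rh(CO)2Cl]2-catalysed intermolecular (5+2) cycloaddition of 1-substituted vinylcyclopropanes with alkynes, applied here to a ring-fused cyclopropane whose vinyl carbon bears the siloxy group. The seven-membered ring closes as a two-bond annulation onto the existing cyclopentane, C7–C8 by migratory insertion and C9–C10 by reductive elimination from the eight-membered rhodacycle. No stereocentre is formed: C1 and C4 are carried through and C5 becomes the enol ether carbon. Two selectivities are needed: cleavage of C5–C10 rather than C5–C1, which the quaternary C1 should secure because insertion there would place rhodium on a fully substituted carbon, and bonding of the methyl-bearing alkyne carbon to C7, which the bulky SiMe3 group should secure by staying distal to the first C–C bond formed.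

**Step 9**
Reactants: 12
Product: 14 4β-hydroxy-9-(trimethylsilyl)dauc-8-en-6-one (5α-H), via silyl ether ketone 13 (not isolated)
Conditions: aq. HF (48%), MeCN, 0 °C → rt
Reagents that add atoms: none
Why: Hydrolysis of the silyl enol ether by C5 protonation and cleavage of the triethylsilyl ether under acidic fluoride (no base, hence no retro-aldol or β-elimination); the proton should enter from the α-face, which carries only the isopropyl group, and the resulting trans-fused ketone with C6 anti to isopropyl is also the expected thermodynamic epimer.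

**Step 10**
Reactants: 14
Product: 15 9-(trimethylsilyl)dauc-8-ene-4β,6α-diol
Conditions: Me4NBH(OAc)3, AcOH/MeCN (1:1), −30 → −20 °C
Reagents that add atoms: none
Why: Evans–Saksena directed reduction: the β-oriented C4 hydroxyl exchanges onto boron and delivers hydride to the β-face of the C6 ketone, giving the 1,3-anti diol with the 6α-hydroxyl.

**Step 11**
Reactants: 15
Product: 16 dauc-8-ene-4β,6α-diol (5α-H)
Conditions: CF3CO2H (5 equiv), CH2Cl2, 0 °C; NaHCO3 work-up
Reagents that add atoms: none
Why: Acid protodesilylation of a vinylsilane: ipso protonation at C9 gives the tertiary C8 cation stabilised by β-silicon, which loses SiMe3 and leaves the C8=C9 olefin in place, at a stage with no ketone or ester present.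

**Step 12**
Reactants: 16
Product: 17 6α-(tert-butyldimethylsilyloxy)dauc-8-en-4β-ol
Conditions: tBuMe2SiOTf (1.1 equiv), 2,6-lutidine, CH2Cl2, −78 °C
Reagents that add atoms: tert-butyldimethylsilyl triflate, CC(C)(C)[Si](C)(C)OS(=O)(=O)C(F)(F)F
Why: Selective silylation of the secondary C6 hydroxyl; the tertiary C4 hydroxyl flanked by isopropyl should not react at −78 °C.

**Step 13**
Reactants: 18 4-(benzyloxy)-3-methoxybenzoic acid
Product: 19 4-(benzyloxy)-3-methoxybenzoyl chloride
Conditions: (COCl)2, DMF (cat.), CH2Cl2, 0 °C → rt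
Reagents that add atoms: oxalyl chloride, ClC(=O)C(=O)Cl
Why: Standard acid chloride formation through the chloroiminium (Vilsmeier-type) catalyst; the benzyl ether keeps the phenol masked.

**Step 14**
Reactants: 17; 19
Product: 21 6α-(tert-butyldimethylsilyloxy)dauc-8-en-4β-yl 4-(benzyloxy)-3-methoxybenzoate, via lithium alkoxide 20 (not isolated)
Conditions: n-BuLi (1.05 equiv), THF, −78 °C; then 19, −78 → 0 °C
Reagents that add atoms: none
Why: O-acylation of a preformed lithium alkoxide with an aroyl chloride is the established way to esterify hindered tertiary alcohols; the bulky α-oriented silyl ether is trans to the β-alkoxide and should not migrate at low temperature.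

**Step 15**
Reactants: 21
Product: 22 6α-hydroxydauc-8-en-4β-yl 4-(benzyloxy)-3-methoxybenzoate
Conditions: HF·pyridine, pyridine, THF, 0 °C → rt
Reagents that add atoms: none
Why: Buffered fluoride cleavage of the secondary silyl ether; the mildly acidic medium avoids the alkoxide that could trigger acyl migration from O4 to O6.

**Step 16**
Reactants: 22
Product: 23 8α,9α-epoxy-6α-hydroxydaucan-4β-yl 4-(benzyloxy)-3-methoxybenzoate
Conditions: VO(acac)2 (5 mol %), tBuOOH (decane solution), CH2Cl2, 0 °C → rt
Reagents that add atoms: tert-butyl hydroperoxide, CC(C)(C)OO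
Why: Vanadium-catalysed hydroxyl-directed epoxidation of a homoallylic alcohol: the C6 vanadate ester delivers oxygen to the α-face of C8=C9, which is also the face away from the angular methyl, and so sets C8 and C9.

**Step 17**
Reactants: 23
Product: 24 8α,9α-epoxy-6α-hydroxydaucan-4β-yl 4-hydroxy-3-methoxybenzoate (CNP0315707.1)
Conditions: H2 (1 atm), Pd/C (10%), EtOAc, rt
Reagents that add atoms: none
Why: Hydrogenolysis of the aryl benzyl ether under neutral conditions frees the phenol and should leave the tertiary ester, the free C6 hydroxyl and the trisubstituted epoxide untouched.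

**Compound list**
1 | (S)-(+)-terpinen-4-ol | O[C@@]1(C(C)C)CCC(C)=CC1 | starting material
2 | (S)-triethyl{[4-methyl-1-(propan-2-yl)cyclohex-3-en-1-yl]oxy}silane | CC[Si](CC)(CC)O[C@@]1(C(C)C)CCC(C)=CC1 | intermediate
3 | ozonide of 2, 1-methyl-4-(propan-2-yl)-4-(triethylsilyloxy)-7,8,9-trioxabicyclo[4.2.1]nonane (bridgehead epimers) | CC[Si](CC)(CC)O[C@@]1(C(C)C)CCC2(C)OOC(C1)O2 | intermediate
4 | (3S)-6-oxo-3-(propan-2-yl)-3-(triethylsilyloxy)heptanal | CC[Si](CC)(CC)O[C@@](CC=O)(C(C)C)CCC(C)=O | intermediate
5 | (5R)-2-methyl-5-(propan-2-yl)-5-(triethylsilyloxy)cyclopent-1-ene-1-carbaldehyde | CC[Si](CC)(CC)O[C@@]1(C(C)C)CCC(C)=C1C=O | intermediate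
6 | (1R)-1-[(5R)-2-methyl-5-(propan-2-yl)-5-(triethylsilyloxy)cyclopent-1-en-1-yl]ethan-1-ol | CC[Si](CC)(CC)O[C@@]1(C(C)C)CCC(C)=C1[C@@H](C)O | intermediate
7 | (1R)-1-[(1S,2R,5R)-5-methyl-2-(propan-2-yl)-2-(triethylsilyloxy)bicyclo[3.1.0]hexan-1-yl]ethan-1-ol | CC[Si](CC)(CC)O[C@@]2(C(C)C)CC[C@]3(C)C[C@@]32[C@@H](C)O | intermediate
8 | 1-[(1R,2R,5R)-5-methyl-2-(propan-2-yl)-2-(triethylsilyloxy)bicyclo[3.1.0]hexan-1-yl]ethan-1-one | CC[Si](CC)(CC)O[C@@]2(C(C)C)CC[C@]3(C)C[C@@]32C(C)=O | intermediate
9 | lithium enolate of 8 | CC[Si](CC)(CC)O[C@@]2(C(C)C)CC[C@]3(C)C[C@@]32C(=C)O[Li] | intermediate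
10 | tert-butyldimethyl({1-[(1S,2R,5R)-5-methyl-2-(propan-2-yl)-2-(triethylsilyloxy)bicyclo[3.1.0]hexan-1-yl]ethenyl}oxy)silane | CC[Si](CC)(CC)O[C@@]2(C(C)C)CC[C@]3(C)C[C@@]32C(=C)O[Si](C)(C)C(C)(C)C | intermediate
11 | 1-(trimethylsilyl)propyne | CC#C[Si](C)(C)C | starting material
12 | 6-(tert-butyldimethylsilyloxy)-4β-(triethylsilyloxy)-9-(trimethylsilyl)dauca-5,8-diene | CC[Si](CC)(CC)O[C@@]2(C(C)C)CC[C@]3(C)CC([Si](C)(C)C)=C(C)CC(O[Si](C)(C)C(C)(C)C)=C32 | intermediate
13 | 4β-(triethylsilyloxy)-9-(trimethylsilyl)dauc-8-en-6-one (5α-H) | CC[Si](CC)(CC)O[C@@]2(C(C)C)CC[C@]3(C)CC([Si](C)(C)C)=C(C)CC(=O)[C@H]32 | intermediate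
14 | 4β-hydroxy-9-(trimethylsilyl)dauc-8-en-6-one (5α-H) | O[C@@]2(C(C)C)CC[C@]3(C)CC([Si](C)(C)C)=C(C)CC(=O)[C@H]32 | intermediate
15 | 9-(trimethylsilyl)dauc-8-ene-4β,6α-diol | O[C@@]2(C(C)C)CC[C@]3(C)CC([Si](C)(C)C)=C(C)C[C@H](O)[C@H]32 | intermediate
16 | dauc-8-ene-4β,6α-diol | O[C@@]2(C(C)C)CC[C@]3(C)CC=C(C)C[C@H](O)[C@H]32 | intermediate
17 | 6α-(tert-butyldimethylsilyloxy)dauc-8-en-4β-ol | O[C@@]2(C(C)C)CC[C@]3(C)CC=C(C)C[C@H](O[Si](C)(C)C(C)(C)C)[C@H]32 | intermediate
18 | 4-(benzyloxy)-3-methoxybenzoic acid | COc1cc(C(=O)O)ccc1OCc1ccccc1 | starting material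
19 | 4-(benzyloxy)-3-methoxybenzoyl chloride | COc1cc(C(Cl)=O)ccc1OCc1ccccc1 | intermediate
20 | lithium alkoxide of 17 | [Li]O[C@@]2(C(C)C)CC[C@]3(C)CC=C(C)C[C@H](O[Si](C)(C)C(C)(C)C)[C@H]32 | intermediate
21 | 6α-(tert-butyldimethylsilyloxy)dauc-8-en-4β-yl 4-(benzyloxy)-3-methoxybenzoate | COc1cc(C(=O)O[C@@]2(C(C)C)CC[C@]3(C)CC=C(C)C[C@H](O[Si](C)(C)C(C)(C)C)[C@H]32)ccc1OCc1ccccc1 | intermediate
22 | 6α-hydroxydauc-8-en-4β-yl 4-(benzyloxy)-3-methoxybenzoate | COc1cc(C(=O)O[C@@]2(C(C)C)CC[C@]3(C)CC=C(C)C[C@H](O)[C@H]32)ccc1OCc1ccccc1 | intermediate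
23 | 8α,9α-epoxy-6α-hydroxydaucan-4β-yl 4-(benzyloxy)-3-methoxybenzoate | COc1cc(C(=O)O[C@@]2(C(C)C)CC[C@]3(C)C[C@@H]4O[C@]4(C)C[C@H](O)[C@H]32)ccc1OCc1ccccc1 | intermediate
24 | 8α,9α-epoxy-6α-hydroxydaucan-4β-yl 4-hydroxy-3-methoxybenzoate (CNP0315707.1) | COc1cc(C(=O)O[C@@]2(C(C)C)CC[C@]3(C)C[C@@H]4O[C@]4(C)C[C@H](O)[C@H]32)ccc1O | target

**Step count**
Total: 17 steps. Longest linear sequence: 16 steps (steps 1–12 and 14–17, from 1 to 24); step 13 is a one-step side branch.

**Steps most likely to fail**

Step 8. The rhodium may insert slowly into the fully substituted cyclopropane, the vinylcyclopropane may isomerise before the alkyne is captured, or the silylalkyne may insert with the opposite orientation or not at all because C10 sits next to quaternary C1. The fallback builds the same ring by sigmatropic transfer of an allyl group and ring-closing metathesis; it sets out from enal 5 and returns at diol 16. Asymmetric allylation of 5 with (−)-B-allyldiisopinocampheylborane should give the (S)-homoallylic alcohol F1. Its potassium alkoxide (KH, 18-crown-6, THF) should undergo anionic oxy-Cope rearrangement through a chair with the C6–allyl bond on the α-face, moving the allyl group to C1 with chirality transfer from C6 and giving, after C5 protonation, the aldehyde F2. If the epimeric carbinol proves to be the one that rearranges to the α-face, the (+)-borane is used instead. CH2=C(CH3)CH2MgCl then adds to give the carbinol F3. Ring-closing metathesis with the second-generation Grubbs catalyst RuCl2(=CHPh)(H2IMes)(PCy3) closes C8=C9 in the cycloheptenol F4. Dess–Martin oxidation gives the ketone F5, aqueous HF in MeCN the ketol F6, and reduction with Me4NBH(OAc)3 as in step 10 gives 16.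

Step 14. Acylation of the crowded tertiary alkoxide may be incomplete, with silyl transfer from O6 to O4 or elimination competing. The fallback forms the ester by hemiacetal oxidation instead of acylation; it sets out from ketol 14 and returns at 22. Protodesilylation of 14 (CF3CO2H, CH2Cl2, −20 °C) gives the C9–H ketol F7. Evans–Tishchenko reaction of F7 with 4-(benzyloxy)-3-methoxybenzaldehyde and catalytic SmI2 in THF at −10 °C should form the hemiacetal at O4 and transfer its hydride to the β-face of C6. This gives 22 directly, with the ester on C4 and the free 6α-hydroxyl, and makes steps 10–15 unnecessary.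

Step 5. Facial selectivity may be poor if the silyl ether oxygen competes as a directing group or the reactive rotamer differs from the A(1,3) model. The fallback uses reagent-controlled cyclopropanation of the primary allylic alcohol; it sets out from enal 5 and returns at ketone 8. Luche reduction (NaBH4, CeCl3·7H2O, MeOH) gives the primary allylic alcohol F8. Charette cyclopropanation with Zn(CH2I)2·DME and the butylboronate of N,N,N',N'-tetramethyltartaramide (the enantiomer that delivers CH2 to the α-face) gives the cyclopropylmethanol F9. Dess–Martin oxidation gives the aldehyde F10, MeMgBr the carbinol F11 as C6 epimers, and a second Dess–Martin oxidation gives 8.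

**Further compounds**
F1 | step 8 | (1S)-1-[(5R)-2-methyl-5-(propan-2-yl)-5-(triethylsilyloxy)cyclopent-1-en-1-yl]but-3-en-1-ol | CC[Si](CC)(CC)O[C@@]1(C(C)C)CCC(C)=C1[C@H](CC=C)O
F2 | step 8 | 2-methyl-5-(propan-2-yl)-2-(prop-2-en-1-yl)-5-(triethylsilyloxy)cyclopentane-1-carbaldehyde (allyl cis to isopropyl; CHO cis to OSiEt3 and methyl) | CC[Si](CC)(CC)O[C@@]1(C(C)C)CC[C@](C)(CC=C)[C@H]1C=O
F3 | step 8 | 3-methyl-1-[2-methyl-5-(propan-2-yl)-2-(prop-2-en-1-yl)-5-(triethylsilyloxy)cyclopentyl]but-3-en-1-ol (C6 epimers) | CC[Si](CC)(CC)O[C@@]1(C(C)C)CC[C@](C)(CC=C)[C@H]1C(O)CC(C)=C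
F4 | step 8 | 4β-(triethylsilyloxy)dauc-8-en-6-ol (5α-H, C6 epimers) | CC[Si](CC)(CC)O[C@@]2(C(C)C)CC[C@]3(C)CC=C(C)CC(O)[C@H]32
F5 | step 8 | 4β-(triethylsilyloxy)dauc-8-en-6-one (5α-H) | CC[Si](CC)(CC)O[C@@]2(C(C)C)CC[C@]3(C)CC=C(C)CC(=O)[C@H]32
F6 | step 8 | 4β-hydroxydauc-8-en-6-one (5α-H) | O[C@@]2(C(C)C)CC[C@]3(C)CC=C(C)CC(=O)[C@H]32
F7 | step 14 | 4β-hydroxydauc-8-en-6-one (5α-H) | O[C@@]2(C(C)C)CC[C@]3(C)CC=C(C)CC(=O)[C@H]32
F8 | step 5 | [(5R)-2-methyl-5-(propan-2-yl)-5-(triethylsilyloxy)cyclopent-1-en-1-yl]methanol | CC[Si](CC)(CC)O[C@@]1(C(C)C)CCC(C)=C1CO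
F9 | step 5 | [(1S,2R,5R)-5-methyl-2-(propan-2-yl)-2-(triethylsilyloxy)bicyclo[3.1.0]hexan-1-yl]methanol (cyclopropane CH2 cis to isopropyl) | CC[Si](CC)(CC)O[C@@]2(C(C)C)CC[C@]3(C)C[C@@]32CO
F10 | step 5 | 5-methyl-2-(propan-2-yl)-2-(triethylsilyloxy)bicyclo[3.1.0]hexane-1-carbaldehyde (cyclopropane CH2 cis to isopropyl) | CC[Si](CC)(CC)O[C@@]2(C(C)C)CC[C@]3(C)C[C@@]32C=O
F11 | step 5 | 1-[5-methyl-2-(propan-2-yl)-2-(triethylsilyloxy)bicyclo[3.1.0]hexan-1-yl]ethan-1-ol (C6 epimers, one of them 7) | CC[Si](CC)(CC)O[C@@]2(C(C)C)CC[C@]3(C)C[C@@]32C(C)O
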